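The trap in this series is to treat a yield as a property of the recipe and carry it unchanged to a weaker charge. One reaction, starting material to target, runs here at several charges.

| flask | starting material | target | time |
|---|---|---|---|
| larch | 0.0800 M |  |  |
| cedar | 0.0400 M |  |  |
| elm | 0.0800 M | 0.0400 M |  |
| oak | 0.0230 M |  | 7.9 h |

- larch run (time / h: [target] / M): 0.28: 0.0056; 0.86: 0.0149; 1.6: 0.0233; 2.6: 0.0311; 3.7: 0.0359; 5.0: 0.0382; 6.4: 0.0410; 7.9: 0.0428
- cedar run (time / h: [target] / M): 0.28: 0.0013; 0.86: 0.0062; 1.6: 0.0084; 2.6: 0.0131; 3.7: 0.0141; 5.0: 0.0157; 6.4: 0.0168; 7.9: 0.0164
- elm run (time / h: [target] / M): 0.28: 0.0466; 0.86: 0.0557; 1.6: 0.0635; 2.6: 0.0719; 3.7: 0.0766; 5.0: 0.0792; 6.4: 0.0808; 7.9: 0.0819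

(each reading ± 8 × 10⁻⁴ M)

- Overall: starting material -> target.
- Constant volume, constant temperature.
- The analysis sees a species whether free or bound.
- An order is taken over about fifteen percent of the charge, up and down.

- apparent order in [starting material] of the starting rate, round the charge of the larch run (the rate where two percent of its starting material have turned into target) (one fixed amount of target, the same in the runs compared)
- target in the oak run at 7.9 h, as a share of the starting material charged
- which of these the readings show (two substrates go astray together / the product speeds the reaction / the product binds the substrate / nothing beyond the main steps / the substrate is lost by itself)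

My own reckoning builds the flask up one process at a time. Take the main step first: the larch run makes 0.0056 M of target in 0.28 h, and the cedar run makes a like amount, 0.0062 M, in 0.86 h. So the rate goes as [starting material] to the power 1.47, a reading with wide scatter. Scaled to the oak charge, this gives a rate per unit of charge of 0.139 h⁻¹. Treated as first-order over 7.9 h, that reckoning puts 66.6% of the oak charge into target.

Next comes any action of target itself. By its last reading the elm run has gained 0.0419 M, and the larch run holds 0.0428 M, so the share stays at 66.6%.

Last comes the loss. Both runs flatten below their charge, the larch run at 0.0428 M of 0.0800 M, so a second exit exists. At one moment, target rate over loss rate is an instantaneous selectivity, and it drifts down as [starting material] falls if the target path has the higher order. A run sums that drift into its odds, target over the part of the charge not target at that time. These read 1.15 for larch and 0.695 for cedar at their last readings, a rise with charge to the power 0.727. Carried down to the oak charge, the odds of target against the rest of the charge come to 0.465, which is a share of 31.7%.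

The forecast gives order 1.35, share 33% and the verdict the substrate is lost by itself, holding that starting material is “lost by a path of lower order than the product path”. My order is higher and my share lower.

The flask gives order 1.4, share 31.3% and the verdict the substrate is lost by itself.

    2 starting material ⇌ substrate dimer, settled at all times (11.10 M⁻¹)
    substrate dimer → target + starting material (1.102 h⁻¹)
    starting material → decomposed substrate (0.2110 h⁻¹)

The oak share of 31.3% means odds of 0.455, beside the 0.465 carried from larch and cedar. The verdict would have had to change had the elm run's rate parted from the larch run's, but their ratio reads 1.0. In the oak run, the conversion of starting material into decomposed substrate lowers target from 58.6% to 31.3%, which takes the odds from 1.42 down to 0.455.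

The runs come from a simulation for substances that don't exist; noise was put on by code.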